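Ring A is cut at C1–C2 and C3–C4. C2–C3 come from methyl bis(2,2,2-trifluoroethyl)phosphonoacetate, which joins a ring B aldehyde ester in one pot by Z-olefination (C1=C2) and then Dieckmann closure (C3–C4). The temporary 1-en-3-one is erased through an enol triflate and hydrogen.
Enabling feature: in ring A, C1–C3 are bare methylenes between two quaternary carbons. C10 makes a C1 aldehyde non-enolisable and leaves the derived enoate without a gamma hydrogen, and C4 is alpha to the C18 ester and so a latent enolate. C1 and C4 sit trans-diequatorial on the adjacent ring B atoms C10 and C5, one two-carbon bridge apart.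
The ring B precursor is assembled from three parts on a 3-methyl-4-substituted cyclohexenone: a vinyl cuprate (C1, anti to the C5 arm), then the chiral-pool iodide C11–C16 at C9. C5 comes from a catalytic ketone reduction relayed by a Johnson–Claisen rearrangement, and C10, C9 and C4 are relayed from C5.
Endgame: C17 by Wittig methylenation of the 8-ketone, which keeps the C9 chain equatorial, and the C15 acid by oxidation of a primary alcohol.
Ring order: ring B is bought as 2-methylcyclohex-2-en-1-one, and ring A is formed last, in the key step.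

Key step: step 12

Remark: labdane numbering is used throughout. C4, the alpha carbon of the propanoate arm, is an inconsequential epimer mixture in every intermediate before the key step, where enolisation erases it, so it carries no stereo label there.

Step 1
Reactants: 1 2-methylcyclohex-2-en-1-one
Product: 2 (1S)-2-methylcyclohex-2-en-1-ol
Conditions: (R)-2-methyl-CBS-oxazaborolidine [(3aR)-1-methyl-3,3-diphenyltetrahydro-3H-pyrrolo[1,2-c][1,3,2]oxazaborole] (10 mol %), BH3·SMe2, THF, −20 °C; MeOH
Reagents that add atoms: none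
Why: Corey–Bakshi–Shibata reduction, in which the catalyst binds the carbonyl away from the more demanding 2-methylvinyl flank and delivers hydride to one face only, giving 1,2-reduction and setting the carbinol centre (S) from which C5 is relayed.

Step 2
Reactants: 2 (1S)-2-methylcyclohex-2-en-1-ol
Product: 4 methyl 2-[(1S)-2-methylcyclohex-2-en-1-yl]propanoate, via ketene acetal 3 (not isolated)
Conditions: EtC(OMe)3, EtCO2H (cat.), xylene, 140 °C, MeOH distilled off
Reagents that add atoms: trimethyl orthopropionate, CCC(OC)(OC)OC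
Why: Johnson orthoester Claisen rearrangement, in which exchange and loss of methanol give 3, whose [3,3] shift within the ring can only be suprafacial, so the C–O stereocentre is traded for the C4–C5 bond on the same face (C5 set) and the methyl ester is delivered directly.

Step 3
Reactants: 4 methyl 2-[(1S)-2-methylcyclohex-2-en-1-yl]propanoate
Product: 5 methyl 2-[(1S)-2-methyl-4-oxocyclohex-2-en-1-yl]propanoate
Conditions: Rh2(cap)4 [dirhodium tetrakis(caprolactamate), Rh2(C6H10NO)4] (1 mol %), t-BuOOH (70 % in H2O), 40 °C
Reagents that add atoms: tert-butyl hydroperoxide, CC(C)(C)OO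
Why: Catalytic allylic oxidation by hydrogen abstraction at the least hindered allylic methylene (C8) should give the 3-methylcyclohexenone, as 1-methylcyclohexenes do, under base-free conditions that leave the gamma stereocentre C5 untouched.

Step 4
Reactants: 5 methyl 2-[(1S)-2-methyl-4-oxocyclohex-2-en-1-yl]propanoate
Product: 6 methyl 2-[(1S,2S)-2-ethenyl-2-methyl-4-(trimethylsilyloxy)cyclohex-3-en-1-yl]propanoate
Conditions: CH2=CHMgBr, CuBr·SMe2 (20 mol %), Me3SiCl, HMPA, THF, −78 °C; Et3N, pentane work-up
Reagents that add atoms: vinylmagnesium bromide, C=C[Mg]Br; chlorotrimethylsilane, C[Si](C)(C)Cl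
Why: Chlorosilane-accelerated copper-catalysed conjugate addition, in which the vinyl group attacks C10 axially and anti to the neighbouring C5 arm, as is general for 4-substituted cyclohexenones, so the quaternary centre is set (vinyl trans, methyl cis to the arm) and silylation stores the enolate regiospecifically at C8=C9.

Step 5
Reactants: 7 (3R)-5-methoxy-3-methyl-5-oxopentanoic acid (methyl hydrogen (R)-3-methylglutarate)
Product: 8 methyl (3R)-5-hydroxy-3-methylpentanoate
Conditions: BH3·SMe2, THF, 0 °C → rt; MeOH
Reagents that add atoms: none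
Why: Borane reduces the free carboxylic acid chemoselectively through its acyloxyborane while the methyl ester survives, which differentiates the two ends of the glutarate without touching the C13 stereocentre.

Step 6
Reactants: 8 methyl (3R)-5-hydroxy-3-methylpentanoate
Product: 9 methyl (3R)-5-(tert-butyldimethylsilyloxy)-3-methylpentanoate
Conditions: t-BuMe2SiCl, imidazole, DMF, rt
Reagents that add atoms: tert-butyldimethylsilyl chloride, CC(C)(C)[Si](C)(C)Cl
Why: Imidazole-promoted silylation caps the primary alcohol (future C15) at once and so also prevents lactonisation of the hydroxy ester.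

Step 7
Reactants: 9 methyl (3R)-5-(tert-butyldimethylsilyloxy)-3-methylpentanoate
Product: 10 (3S)-5-(tert-butyldimethylsilyloxy)-3-methylpentan-1-ol
Conditions: LiAlH4, Et2O, 0 °C
Reagents that add atoms: none
Why: Hydride reduction of the ester to the primary alcohol (future C11) leaves the silyl ether and the remote stereocentre untouched (the descriptor changes only through CIP priorities).

Step 8
Reactants: 10 (3S)-5-(tert-butyldimethylsilyloxy)-3-methylpentan-1-ol
Product: 11 tert-butyl{[(3R)-5-iodo-3-methylpentyl]oxy}dimethylsilane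
Conditions: I2, PPh3, imidazole, CH2Cl2, 0 °C
Reagents that add atoms: iodine, II
Why: Appel-type iodination displaces the oxyphosphonium ion by SN2 at the primary carbon under neutral conditions that the silyl ether tolerates.

Step 9
Reactants: 6 methyl 2-[(1S,2S)-2-ethenyl-2-methyl-4-(trimethylsilyloxy)cyclohex-3-en-1-yl]propanoate; 11 tert-butyl{[(3R)-5-iodo-3-methylpentyl]oxy}dimethylsilane
Product: 13 methyl 2-[(1S,2S,3R)-3-[(3S)-5-(tert-butyldimethylsilyloxy)-3-methylpentyl]-2-ethenyl-2-methyl-4-oxocyclohexyl]propanoate, via ammonium enolate 12 (not isolated)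
Conditions: BnMe3N+ F− (1.0 equiv, dried), 4 Å MS, THF, −20 °C → rt; then NaOMe (cat.), MeOH, rt
Reagents that add atoms: none
Why: Fluoride-promoted regiospecific alkylation of a silyl enol ether, in which the single equivalent of fluoride is consumed by the far more labile trimethylsilyl enol ether to unmask enolate 12 only at C8=C9, SN2 attack on the primary iodide forms C9–C11, and methoxide equilibration next to the ketone places the chain equatorial (trans to vinyl).

Step 10
Reactants: 13 methyl 2-[(1S,2S,3R)-3-[(3S)-5-(tert-butyldimethylsilyloxy)-3-methylpentyl]-2-ethenyl-2-methyl-4-oxocyclohexyl]propanoate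
Product: 14 methyl 2-[(6R,7S,8S)-6-[(3S)-5-(tert-butyldimethylsilyloxy)-3-methylpentyl]-7-ethenyl-7-methyl-1,4-dioxaspiro[4.5]decan-8-yl]propanoate (C8 ethylene ketal of 13)
Conditions: Me3SiOCH2CH2OSiMe3, Me3SiOSO2CF3 (5 mol %), CH2Cl2, −78 → −20 °C; pyridine
Reagents that add atoms: 1,2-bis(trimethylsilyloxy)ethane, C[Si](C)(C)OCCO[Si](C)(C)C
Why: Silyl triflate-catalysed ketalisation with the bis-silyl ether of glycol works at low temperature on hindered ketones without harming silyl ether, ester or vinyl group, freezes C9, and removes the ketone enolisation sites before the base-mediated key step.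

Step 11
Reactants: 14 C8 ethylene ketal of 13
Product: 16 methyl 2-[(6R,7S,8S)-6-[(3S)-5-(tert-butyldimethylsilyloxy)-3-methylpentyl]-7-formyl-7-methyl-1,4-dioxaspiro[4.5]decan-8-yl]propanoate, via ozonide 15 (not isolated)
Conditions: O3, CH2Cl2, −78 °C; Me2S, −78 °C → rt
Reagents that add atoms: ozone, [O-][O+]=O
Why: Ozonolysis of the only C=C bond (cycloaddition, cycloreversion and recombination to 15, then reductive cleavage) turns the vinyl group into the C1 formyl group on quaternary C10 without touching any stereocentre.

Step 12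
Reactants: 16 ring B aldehyde ester (7-formyl compound above); 17 methyl bis(2,2,2-trifluoroethyl)phosphonoacetate
Product: 20 methyl (13S)-15-(tert-butyldimethylsilyloxy)-8,8-(ethylenedioxy)-3-oxo-17-norlabd-1-en-18-oate, via Z-enoate 18 (not isolated), via potassium enolate 19 (not isolated)
Conditions: 17, KN(SiMe3)2 (1.1 equiv), 18-crown-6, THF, −78 °C, then 16; then KN(SiMe3)2 (1.5 equiv), −78 → −20 °C; AcOH, −78 °C
Reagents that add atoms: none
Why: The potassium anion of 17 adds to the non-enolisable neopentyl aldehyde and the electron-poor phosphonate collapses under kinetic control (Still–Gennari olefination) to Z-enoate 18, which makes C1=C2 and holds the ester carbon C3 cis to C10, within reach of C4. The second portion of base removes the only acidic proton left, H4, and enolate 19 acylates itself at C3 with loss of methoxide (a Dieckmann condensation driven by stoichiometric strong base, as in Claisen condensations of alpha,alpha-disubstituted esters), so 17 acts as a C2–C3 linchpin, nucleophilic at C2 and electrophilic at C3. Ring A closes in a 6-(enolexo)-exo-trig mode across the trans-diequatorial C1 and C4 arms of ring B, which gives the trans-decalin directly. C4, the only new stereocentre, is controlled by allylic 1,3-strain: C3 is tethered through C1 to C10 and must reach the enolate face turned toward C10, and in that arrangement the enolate carbon C18 with its cis oxygen can lie only next to H5, so CO2Me ends equatorial (alpha) and the methyl group axial (beta). An intermolecular C3–C4 bond formation would come from the opposite face, which is why the olefination comes first. The regiochemistry of the condensation is secured because the enoate has neither an alpha nor a gamma proton (C2 vinylic, C10 quaternary), the ketone is a ketal and the side chain ends in a silyl ether, while any E-enoate cannot cyclise and is removed by chromatography.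

Step 13
Reactants: 20 methyl (13S)-15-(tert-butyldimethylsilyloxy)-8,8-(ethylenedioxy)-3-oxo-17-norlabd-1-en-18-oate
Product: 22 methyl (13S)-15-(tert-butyldimethylsilyloxy)-8,8-(ethylenedioxy)-3-(trifluoromethylsulfonyloxy)-17-norlabd-2-en-18-oate, via lithium enolate 21 (not isolated)
Conditions: LiBH(s-Bu)3, THF, −78 °C; PhN(SO2CF3)2, −78 → 0 °C
Reagents that add atoms: N-phenylbis(trifluoromethanesulfonimide), O=S(=O)(N(c1ccccc1)S(=O)(=O)C(F)(F)F)C(F)(F)F
Why: Conjugate reduction with enolate trapping, in which the bulky borohydride, kept from the carbonyl by quaternary C4, adds hydride to the beta-unsubstituted position C1 and the regiodefined enolate 21 is O-sulfonylated to the C2=C3 enol triflate.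

Step 14
Reactants: 22 enol triflate above
Product: 23 methyl (13S)-15-(tert-butyldimethylsilyloxy)-8,8-(ethylenedioxy)-17-norlabdan-18-oate
Conditions: H2 (1 atm), PtO2, NaHCO3, EtOAc, rt
Reagents that add atoms: none
Why: Hydrogenolysis and hydrogenation of an enol triflate over PtO2 replace C–O by C–H and saturate C2=C3, erasing the temporary oxygen at C3 with no stereocentre involved, while bicarbonate buffers the triflic acid so that ketal and silyl ether survive.

Step 15
Reactants: 23 methyl (13S)-15-(tert-butyldimethylsilyloxy)-8,8-(ethylenedioxy)-17-norlabdan-18-oate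
Product: 24 methyl (13S)-15-hydroxy-8-oxo-17-norlabdan-18-oate
Conditions: 2 M aq. HCl, THF, rt
Reagents that add atoms: water, O
Why: Acid hydrolysis cleaves the dioxolane and the primary silyl ether in one operation, and the liberated C8 ketone keeps, or restores by enolisation, the equatorial C9 side chain of the trans-decalin.

Step 16
Reactants: 24 methyl (13S)-15-hydroxy-8-oxo-17-norlabdan-18-oate
Product: 25 methyl (13S)-15-hydroxylabd-8(17)-en-18-oate
Conditions: Ph3PCH3Br, KOt-Bu (4 equiv each), toluene, 0 → 80 °C
Reagents that add atoms: methyltriphenylphosphonium bromide, C[P+](c1ccccc1)(c1ccccc1)c1ccccc1.[Br-]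
Why: Wittig methylenation with excess ylide (one equivalent is held by the alcohol) converts the hindered 8-oxo decalin into the exocyclic C8=C17 methylene, the tertiary C18 ester being inert and C9, if enolised, returning to the equatorial epimer.

Step 17
Reactants: 25 methyl (13S)-15-hydroxylabd-8(17)-en-18-oate
Product: 27 (13S)-18-methoxy-18-oxolabd-8(17)-en-15-oic acid (target), via aldehyde 26 (not isolated)
Conditions: TEMPO (2,2,6,6-tetramethylpiperidin-1-oxyl, 20 mol %), PhI(OAc)2 (2.2 equiv), MeCN–H2O 1:1, rt
Reagents that add atoms: water, O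
Why: Oxoammonium-catalysed oxidation takes the primary alcohol through 26 and its hydrate to the acid without attacking the 1,1-disubstituted alkene, the hindered ester or the beta stereocentre C13.

Compound list
1 | 2-methylcyclohex-2-en-1-one | CC1=CCCCC1=O | starting material
2 | (1S)-2-methylcyclohex-2-en-1-ol | O[C@H]1CCCC=C1C | intermediate
3 | methyl (1S)-2-methylcyclohex-2-en-1-yl ketene acetal of propanoic acid | CC=C(OC)O[C@H]1CCCC=C1C | intermediate
4 | methyl 2-[(1S)-2-methylcyclohex-2-en-1-yl]propanoate | C1CC[C@@H](C(C)C(=O)OC)C(C)=C1 | intermediate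
5 | methyl 2-[(1S)-2-methyl-4-oxocyclohex-2-en-1-yl]propanoate | O=C1CC[C@@H](C(C)C(=O)OC)C(C)=C1 | intermediate
6 | methyl 2-[(1S,2S)-2-ethenyl-2-methyl-4-(trimethylsilyloxy)cyclohex-3-en-1-yl]propanoate | C1(O[Si](C)(C)C)CC[C@@H](C(C)C(=O)OC)[C@](C)(C=C)C=1 | intermediate
7 | (3R)-5-methoxy-3-methyl-5-oxopentanoic acid | COC(=O)C[C@H](C)CC(=O)O | starting material
8 | methyl (3R)-5-hydroxy-3-methylpentanoate | COC(=O)C[C@H](C)CCO | intermediate
9 | methyl (3R)-5-(tert-butyldimethylsilyloxy)-3-methylpentanoate | COC(=O)C[C@H](C)CCO[Si](C)(C)C(C)(C)C | intermediate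
10 | (3S)-5-(tert-butyldimethylsilyloxy)-3-methylpentan-1-ol | OCC[C@H](C)CCO[Si](C)(C)C(C)(C)C | intermediate
11 | tert-butyl{[(3R)-5-iodo-3-methylpentyl]oxy}dimethylsilane | ICC[C@H](C)CCO[Si](C)(C)C(C)(C)C | intermediate
12 | benzyltrimethylammonium C8=C9 enolate from 6 | C1([O-])CC[C@@H](C(C)C(=O)OC)[C@](C)(C=C)C=1.C[N+](C)(C)Cc1ccccc1 | intermediate
13 | C9-alkylated ring B ketone (1S,2S,3R; side chain 3S) | O=C1CC[C@@H](C(C)C(=O)OC)[C@](C)(C=C)[C@H]1CC[C@H](C)CCO[Si](C)(C)C(C)(C)C | intermediate
14 | C8 ethylene ketal of 13 (6R,7S,8S) | O1CCOC13CC[C@@H](C(C)C(=O)OC)[C@](C)(C=C)[C@H]3CC[C@H](C)CCO[Si](C)(C)C(C)(C)C | intermediate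
15 | 1,2,4-trioxolane (ozonide) of the vinyl group of 14 | O1CCOC13CC[C@@H](C(C)C(=O)OC)[C@](C)(C4OCOO4)[C@H]3CC[C@H](C)CCO[Si](C)(C)C(C)(C)C | intermediate
16 | ring B aldehyde ester (C1 formyl on C10; 6R,7S,8S) | O1CCOC13CC[C@@H](C(C)C(=O)OC)[C@](C)(C=O)[C@H]3CC[C@H](C)CCO[Si](C)(C)C(C)(C)C | intermediate
17 | methyl bis(2,2,2-trifluoroethyl)phosphonoacetate | COC(=O)CP(=O)(OCC(F)(F)F)OCC(F)(F)F | starting material
18 | Z-enoate (C1=C2–C3O2Me on C10) | O1CCOC13CC[C@@H](C(C)C(=O)OC)[C@](C)(/C=C\C(=O)OC)[C@H]3CC[C@H](C)CCO[Si](C)(C)C(C)(C)C | intermediate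
19 | potassium C4 ester enolate of 18 | O1CCOC13CC[C@@H](C(C)=C([O-])OC)[C@](C)(/C=C\C(=O)OC)[C@H]3CC[C@H](C)CCO[Si](C)(C)C(C)(C)C.[K+] | intermediate
20 | methyl (13S)-15-(tert-butyldimethylsilyloxy)-8,8-(ethylenedioxy)-3-oxo-17-norlabd-1-en-18-oate | O1CCOC13CC[C@@H]2[C@](C)(C=CC(=O)[C@@]2(C)C(=O)OC)[C@H]3CC[C@H](C)CCO[Si](C)(C)C(C)(C)C | intermediate
21 | lithium C2=C3 enolate from 20 | O1CCOC13CC[C@@H]2[C@](C)(CC=C([O-])[C@@]2(C)C(=O)OC)[C@H]3CC[C@H](C)CCO[Si](C)(C)C(C)(C)C.[Li+] | intermediate
22 | C2=C3 enol triflate | O1CCOC13CC[C@@H]2[C@](C)(CC=C(OS(=O)(=O)C(F)(F)F)[C@@]2(C)C(=O)OC)[C@H]3CC[C@H](C)CCO[Si](C)(C)C(C)(C)C | intermediate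
23 | methyl (13S)-15-(tert-butyldimethylsilyloxy)-8,8-(ethylenedioxy)-17-norlabdan-18-oate | O1CCOC13CC[C@@H]2[C@](C)(CCC[C@@]2(C)C(=O)OC)[C@H]3CC[C@H](C)CCO[Si](C)(C)C(C)(C)C | intermediate
24 | methyl (13S)-15-hydroxy-8-oxo-17-norlabdan-18-oate | O=C1CC[C@@H]2[C@](C)(CCC[C@@]2(C)C(=O)OC)[C@H]1CC[C@H](C)CCO | intermediate
25 | methyl (13S)-15-hydroxylabd-8(17)-en-18-oate | C=C1CC[C@@H]2[C@](C)(CCC[C@@]2(C)C(=O)OC)[C@H]1CC[C@H](C)CCO | intermediate
26 | methyl (13S)-15-oxolabd-8(17)-en-18-oate | C=C1CC[C@@H]2[C@](C)(CCC[C@@]2(C)C(=O)OC)[C@H]1CC[C@H](C)CC=O | intermediate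
27 | (13S)-18-methoxy-18-oxolabd-8(17)-en-15-oic acid | C=C1CC[C@@H]2[C@](C)(CCC[C@@]2(C)C(=O)OC)[C@H]1CC[C@H](C)CC(=O)O | target

Total step count: 17. Longest linear sequence: 13 steps (steps 1–4 and 9–17; the arm through steps 5–8 and 9–17 is equally long).

Steps most likely to fail

Step 12. Deprotonation of the hindered C4–H may be slow. The amide base or the released methoxide may attack the enoate or reopen the non-enolisable beta-keto ester by retro-Claisen cleavage. Z selectivity at the neopentyl aldehyde may also erode. The fallback replaces the acylative closure by an alkylative one. It sets out from 18, isolated after the olefination stage. The conjugated, less shielded ester is reduced with i-Bu2AlH (CH2Cl2, −78 °C) to the Z-allylic alcohol F1. MsCl, Et3N and LiCl convert it into the Z-allylic chloride F2. KN(SiMe3)2 (THF, −78 → 0 °C) closes ring A by intramolecular ester enolate alkylation, through the same H5-eclipsed arrangement that places CO2Me equatorial, to the 1-ene F3. Hydrogenation over Pd/C then comes back to the route at 23, so steps 13 and 14 are no longer needed.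

Step 9. SN2 attack on an unactivated iodide by an enolate carbon next to a quaternary centre may be slow. Proton transfer, O-alkylation, polyalkylation and fluoride attack on the silyl ether could then compete. The fallback forms C9–C11 by a Lewis acid aldol reaction instead. It sets out from 6 and 10. Alcohol 10 is oxidised with Dess–Martin periodinane to (3R)-5-(tert-butyldimethylsilyloxy)-3-methylpentanal F4. A Mukaiyama aldol addition of 6 to F4 (BF3·OEt2, CH2Cl2, −78 °C) gives the beta-hydroxy ketone F5. Mesylation and elimination (MsCl, excess Et3N) give the exocyclic enone F6. Conjugate reduction with [(Ph3P)CuH]6 leaves the vinyl group intact, and methoxide equilibration then comes back to the route at 13.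

Step 13. Competing 1,2-reduction of the enone, or incomplete O-sulfonylation of the hindered enolate, would lower the throughput. The fallback separates the two events. It sets out from 20. Hydrogenation of the enone over Pd/C (EtOAc) gives the saturated beta-keto ester F7. Only C2 of F7 can be deprotonated, so KN(SiMe3)2 followed by PhN(SO2CF3)2 comes back to the route at 22.

Further compounds
F1 | step 12 | Z-allylic alcohol (C1=C2–C3H2OH on C10) | O1CCOC13CC[C@@H](C(C)C(=O)OC)[C@](C)(/C=C\CO)[C@H]3CC[C@H](C)CCO[Si](C)(C)C(C)(C)C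
F2 | step 12 | Z-allylic chloride | O1CCOC13CC[C@@H](C(C)C(=O)OC)[C@](C)(/C=C\CCl)[C@H]3CC[C@H](C)CCO[Si](C)(C)C(C)(C)C
F3 | step 12 | methyl (13S)-15-(tert-butyldimethylsilyloxy)-8,8-(ethylenedioxy)-17-norlabd-1-en-18-oate | O1CCOC13CC[C@@H]2[C@](C)(C=CC[C@@]2(C)C(=O)OC)[C@H]3CC[C@H](C)CCO[Si](C)(C)C(C)(C)C
F4 | step 9 | (3R)-5-(tert-butyldimethylsilyloxy)-3-methylpentanal | O=CC[C@H](C)CCO[Si](C)(C)C(C)(C)C
F5 | step 9 | C9–C11 aldol adduct (beta-hydroxy ketone) | O=C1CC[C@@H](C(C)C(=O)OC)[C@](C)(C=C)C1C(O)C[C@H](C)CCO[Si](C)(C)C(C)(C)C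
F6 | step 9 | exocyclic C9=C11 enone | O=C1CC[C@@H](C(C)C(=O)OC)[C@](C)(C=C)C1=CC[C@H](C)CCO[Si](C)(C)C(C)(C)C
F7 | step 13 | methyl (13S)-15-(tert-butyldimethylsilyloxy)-8,8-(ethylenedioxy)-3-oxo-17-norlabdan-18-oate | O1CCOC13CC[C@@H]2[C@](C)(CCC(=O)[C@@]2(C)C(=O)OC)[C@H]3CC[C@H](C)CCO[Si](C)(C)C(C)(C)C
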